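A direct plan would start from ring A: Friedel–Crafts acylation of methoxyhydroquinone A1 to the ω-methoxyacetophenone A2, C-aroylation of its enolate with 3,4,5-tris(benzyloxy)benzoyl chloride A3 to the β-diketone A4, oxidation to the acylquinone A5 so that the enol oxygen could add to the quinone and close ring C to the tribenzyl flavone A6, then hydrogenolysis. Its weakest steps would be:
(a) the oxidative closure of ring C, an untested oxa-Michael addition to a polymerisation-prone quinone, which would leave the O1–C8a bond to the quinone's choice of carbon, need a reductive rescue and fall on the most advanced material;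
(b) the aroylation of an unprotected hydroquinone trianion, where O-acylation and air oxidation would compete;
(c) acid chloride formation and final debenzylation, two steps that would add no skeletal complexity.

**Plan of the new route.** The retrosynthesis cuts ring A at C4a–C5 and C8–C8a, then the C2–C1' bond. Ring A is a para-hydroquinone (oxygen at C5 and C8) with OMe at C7 and H at C6, fused through C4a=C8a to ring C. C5–C8 with their three oxygens are the four carbons of methyl semisquarate, and C4a=C8a is the C5=C6 bond of a 4-pyranone. Ring C is therefore bought (pyromeconic acid), ring B is attached by Suzuki coupling, and ring A is made last by 4π opening and 6π closure of a 4-pyranonyl-4-hydroxycyclobutenone, which gives the hydroquinone without an oxidant. No quinone, no O1–C8a closure, no enolate aroylation and no Friedel–Crafts step occur.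

Key step: step 8

Remark: pyrogallol, 3-hydroxy-4H-pyran-4-one and dimethyl squarate are taken as commercial. The target is achiral; compounds 9, 12 and 14 are racemic and their single stereocentre is erased on the way.

Step 1
Reactants: 1 pyrogallol (benzene-1,2,3-triol)
Product: 2 1,2,3-tris(methoxymethoxy)benzene
Conditions: MOMCl (3.6 equiv), iPr2NEt (4.5 equiv), CH2Cl2, 0 °C → rt, Ar
Reagents that add atoms: chloromethyl methyl ether, COCCl
Why: Williamson-type O-alkylation of the three phenols to methoxymethyl acetals; the amine base under argon avoids the autoxidation of pyrogallol seen with stronger bases, and the acetals should survive base, palladium, organolithium and heat but fall to dilute acid at the end.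

Step 2
Reactants: 2 1,2,3-tris(methoxymethoxy)benzene
Product: 3 4,4,5,5-tetramethyl-2-[3,4,5-tris(methoxymethoxy)phenyl]-1,3,2-dioxaborolane
Conditions: [Ir(OMe)(cod)]2 (1.5 mol %), 4,4'-di-tert-butyl-2,2'-bipyridine (3 mol %), B2pin2 (0.6 equiv), THF, 80 °C
Reagents that add atoms: bis(pinacolato)diboron, CC1(C)OB(OC1(C)C)B1OC(C)(C)C(C)(C)O1
Why: Iridium-catalysed aromatic C–H borylation is sterically controlled and should take the only C–H bond without an ortho substituent (C5 of 2), giving the 3,4,5-trioxygenated arylboronate in one step.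

Step 3
Reactants: 4 3-hydroxy-4H-pyran-4-one (pyromeconic acid)
Product: 5 2-bromo-3-hydroxy-4H-pyran-4-one
Conditions: NBS (1.02 equiv), MeCN, 0 °C → rt, dark
Reagents that add atoms: N-bromosuccinimide, O=C1CCC(=O)N1Br
Why: Electrophilic bromination of the enol; C2 is ortho to the enolic hydroxyl and alpha to the ring oxygen, the site at which 3-hydroxy-4-pyranones react with aldehydes and halogens, so one equivalent should give the 2-bromide only.

Step 4
Reactants: 5 2-bromo-3-hydroxy-4H-pyran-4-one
Product: 6 2-bromo-3-methoxy-4H-pyran-4-one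
Conditions: MeI (1.5 equiv), K2CO3 (1.5 equiv), acetone, 40 °C
Reagents that add atoms: iodomethane, CI
Why: Williamson O-methylation of the acidic enolic hydroxyl with a weak base; this installs the future 3-OMe of the flavone.

Step 5
Reactants: 3 4,4,5,5-tetramethyl-2-[3,4,5-tris(methoxymethoxy)phenyl]-1,3,2-dioxaborolane; 6 2-bromo-3-methoxy-4H-pyran-4-one
Product: 7 3-methoxy-2-[3,4,5-tris(methoxymethoxy)phenyl]-4H-pyran-4-one
Conditions: Pd(dppf)Cl2 (3 mol %), K3PO4 (2 equiv), 1,4-dioxane/H2O 6:1, 70 °C, Ar
Reagents that add atoms: none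
Why: Suzuki–Miyaura coupling; the C2–Br bond of 6 is a vinylogous acyl bromide that adds readily to zerovalent palladium, and the mild phosphate base limits hydrolytic displacement of bromide, so the C2–C1' bond of the flavone should form cleanly.

Step 6
Reactants: 8 dimethyl squarate (3,4-dimethoxycyclobut-3-ene-1,2-dione)
Product: 10 3-methoxycyclobut-3-ene-1,2-dione (methyl semisquarate), via hydroxycyclobutenone 9 (not isolated)
Conditions: LiAlH(OtBu)3 (1.05 equiv), THF, −78 °C; 1 M HCl quench; then conc. HCl (cat.), CH2Cl2, rt; rapid chromatography, store cold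
Reagents that add atoms: none
Why: Mono-1,2-reduction of a dialkyl squarate by a bulky alkoxyaluminium hydride, then acid-promoted allylic transposition of the carbinol with loss of methanol, the established reduction–elimination route to alkyl semisquarates; the stereocentre of racemic 9 disappears in 10.

Step 7
Reactants: 7 3-methoxy-2-[3,4,5-tris(methoxymethoxy)phenyl]-4H-pyran-4-one; 10 3-methoxycyclobut-3-ene-1,2-dione
Product: 12 4-hydroxy-3-methoxy-4-{5-methoxy-4-oxo-6-[3,4,5-tris(methoxymethoxy)phenyl]-4H-pyran-2-yl}cyclobut-2-en-1-one (racemic), via 6-lithiopyranone 11 (not isolated)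
Conditions: lithium 2,2,6,6-tetramethylpiperidide (1.15 equiv, from 2,2,6,6-tetramethylpiperidine and n-BuLi), THF, −78 °C, 20 min; then 10 (1.4 equiv), THF, −78 °C, 30 min; sat. NH4Cl at −78 °C
Reagents that add atoms: none
Why: Deprotonation then 1,2-addition: hindered lithium amides metalate 4-pyranones and chromones at the carbon alpha to the ring oxygen, of which only C6 is free in 7 (the aryl C–H bonds ortho to the acetals are far less acidic at −78 °C), and organolithiums add to an alkyl semisquarate at the ketone next to the methoxy-bearing carbon because the other carbonyl is a deactivated vinylogous ester; the carbinol centre forms as a racemate and is erased in step 8.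

Step 8
Reactants: 12 4-hydroxy-3-methoxy-4-{5-methoxy-4-oxo-6-[3,4,5-tris(methoxymethoxy)phenyl]-4H-pyran-2-yl}cyclobut-2-en-1-one
Product: 15 5,8-dihydroxy-3,7-dimethoxy-2-[3,4,5-tris(methoxymethoxy)phenyl]-4H-chromen-4-one, via dienylketene 13 (not isolated), via 4aH-chromenedione 14 (not isolated)
Conditions: degassed p-xylene (0.02 M), 135 °C, Ar, dark, 1–2 h; cool and isolate under Ar
Reagents that add atoms: none
Why: Heating should open the cyclobutenone by conrotatory 4π electrocyclic cleavage of the C1–C4 bond, and the torquoselectivity of this opening sends the donor hydroxyl outward, so the pyranonyl group lies cis to the ketene in the (Z)-dienylketene 13. Ring A then closes by thermal 6π electrocyclisation of the ketene C=C, the C(OMe)=C(OH) bond and the adjacent C=C bond of the pyranone (forming C5–C4a of the flavone), and dienone 14, whose C4a–H lies between two carbonyls, tautomerises at once to the aromatic hydroquinone. The closest known reaction type is the thermal rearrangement of 4-aryl-, 4-heteroaryl- and 4-alkenyl-4-hydroxycyclobutenones to hydroquinones (Moore rearrangement). No stereocentre remains, since those of 12 and 14 are destroyed on the way. The regiochemistry is fixed by connectivity and needs no control: the carbinol carbon becomes C8, its methoxy neighbour C7, the CH carbon C6 and the ketene carbon C5, and the ketene can reach only the pyranone carbon next to the C4 carbonyl, which is also the nucleophilic beta carbon of the ring enol ether and so matched to the electrophilic ketene carbon. The only selectivity the step needs is outward rotation of the hydroxyl, secured by its donor character, and the hydroquinone oxidation level arises without any oxidant, so exclusion of air is the sole precaution.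

Step 9
Reactants: 15 5,8-dihydroxy-3,7-dimethoxy-2-[3,4,5-tris(methoxymethoxy)phenyl]-4H-chromen-4-one
Product: 16 5,8,3',4',5'-pentahydroxy-3,7-dimethoxyflavone (target)
Conditions: 2 M HCl in degassed MeOH, 45 °C, Ar; evaporate; crystallise under Ar
Reagents that add atoms: none
Why: Acid-catalysed transacetalisation of the three aryl methoxymethyl ethers with methanol, which carries the formaldehyde unit away as dimethoxymethane and keeps it from the nucleophilic C6; aryl methyl ethers and the chelated pyranone are inert, the acidic medium under argon protects the hydroquinone from autoxidation, and no stereocentre is involved.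

**Compound list**
1 | pyrogallol (benzene-1,2,3-triol) | Oc1cccc(O)c1O | starting material
2 | 1,2,3-tris(methoxymethoxy)benzene | COCOc1cccc(OCOC)c1OCOC | intermediate
3 | 4,4,5,5-tetramethyl-2-[3,4,5-tris(methoxymethoxy)phenyl]-1,3,2-dioxaborolane | COCOc1cc(B2OC(C)(C)C(C)(C)O2)cc(OCOC)c1OCOC | intermediate
4 | 3-hydroxy-4H-pyran-4-one (pyromeconic acid) | O=c1ccocc1O | starting material
5 | 2-bromo-3-hydroxy-4H-pyran-4-one | O=c1ccoc(Br)c1O | intermediate
6 | 2-bromo-3-methoxy-4H-pyran-4-one | COc1c(Br)occc1=O | intermediate
7 | 3-methoxy-2-[3,4,5-tris(methoxymethoxy)phenyl]-4H-pyran-4-one | COCOc1cc(-c2occc(=O)c2OC)cc(OCOC)c1OCOC | intermediate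
8 | dimethyl squarate (3,4-dimethoxycyclobut-3-ene-1,2-dione) | COC1=C(OC)C(=O)C1=O | starting material
9 | 4-hydroxy-2,3-dimethoxycyclobut-2-en-1-one (racemic) | COC1=C(OC)C(O)C1=O | intermediate
10 | 3-methoxycyclobut-3-ene-1,2-dione (methyl semisquarate) | COC1=CC(=O)C1=O | intermediate
11 | 6-lithio-3-methoxy-2-[3,4,5-tris(methoxymethoxy)phenyl]-4H-pyran-4-one | [Li]c1cc(=O)c(OC)c(-c2cc(OCOC)c(OCOC)c(OCOC)c2)o1 | intermediate
12 | 4-hydroxy-3-methoxy-4-{5-methoxy-4-oxo-6-[3,4,5-tris(methoxymethoxy)phenyl]-4H-pyran-2-yl}cyclobut-2-en-1-one (racemic) | COC1=CC(=O)C1(O)c1cc(=O)c(OC)c(-c2cc(OCOC)c(OCOC)c(OCOC)c2)o1 | intermediate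
13 | (3Z)-4-hydroxy-3-methoxy-4-{5-methoxy-4-oxo-6-[3,4,5-tris(methoxymethoxy)phenyl]-4H-pyran-2-yl}buta-1,3-dien-1-one (dienylketene) | O=C=C/C(OC)=C(O)\c1cc(=O)c(OC)c(-c2cc(OCOC)c(OCOC)c(OCOC)c2)o1 | intermediate
14 | 8-hydroxy-3,7-dimethoxy-2-[3,4,5-tris(methoxymethoxy)phenyl]-4aH-chromene-4,5-dione (racemic) | COC1=CC(=O)C2C(=O)C(OC)=C(c3cc(OCOC)c(OCOC)c(OCOC)c3)OC2=C1O | intermediate
15 | 5,8-dihydroxy-3,7-dimethoxy-2-[3,4,5-tris(methoxymethoxy)phenyl]-4H-chromen-4-one | COCOc1cc(-c2oc3c(O)c(OC)cc(O)c3c(=O)c2OC)cc(OCOC)c1OCOC | intermediate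
16 | 5,8,3',4',5'-pentahydroxy-3,7-dimethoxyflavone | COc1cc(O)c2c(=O)c(OC)c(-c3cc(O)c(O)c(O)c3)oc2c1O | target

**Step count.** Total: 9 steps. Longest linear sequence: 6 steps (1 → 2 → 3 → 7 → 12 → 15 → 16; the branch from 4 is equally long).

**Steps most likely to fail**

Step 7. Metalation may occur at another site (C5 of the pyranone or ortho to an acetal on ring B), the lithiated pyranone may add to unmetalated 7 or ring-open before it meets 10, or proton transfer and conjugate addition may compete at the semisquarate. The fallback makes the carbanion by halogen–metal exchange instead of deprotonation. Compound 7 would be zincated with TMPZnCl·LiCl (THF, 25 °C), a base under which zincated pyranones and chromones are stable, and quenched with I2 to give 6-iodo-3-methoxy-2-[3,4,5-tris(methoxymethoxy)phenyl]-4H-pyran-4-one F1, whose constitution can be proven before it is committed. Iodine–magnesium exchange of F1 with iPrMgCl·LiCl (THF, −40 °C) would give a less basic Grignard reagent, and its addition to 10 followed by NH4Cl would return the route at 12.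

Step 8. The ketene may be captured by its own hydroxyl after inward rotation (butenolide formation), closure onto the electron-poor pyranone double bond may be slow enough for the aldoketene to oligomerise, or the free hydroquinone may autoxidise during isolation. The fallback removes the free carbinol from play. Compound 12 would be silylated (Me3SiCl, Et3N, cat. DMAP, CH2Cl2, 0 °C) to 3-methoxy-4-{5-methoxy-4-oxo-6-[3,4,5-tris(methoxymethoxy)phenyl]-4H-pyran-2-yl}-4-(trimethylsilyloxy)cyclobut-2-en-1-one F2. Thermolysis of F2 in p-xylene should give the mono-silylated, far less air-sensitive 5-hydroxy-3,7-dimethoxy-8-(trimethylsilyloxy)-2-[3,4,5-tris(methoxymethoxy)phenyl]-4H-chromen-4-one F3, since silyl ethers of this kind are known to rearrange without lactone formation. The HCl/MeOH conditions of step 9 would cleave the silyl ether together with the acetals, so the fallback returns at 16.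

Step 6. Over-reduction of the squarate, or hydrolysis of the labile vinylogous ester to semisquaric acid during the acid step and isolation, may leave little 10. The fallback replaces hydride addition and elimination by substitution and hydrodehalogenation. Compound 8 would be half-hydrolysed (NaOH, 1 equiv, aq. THF, 0 °C; then HCl) to 3-hydroxy-4-methoxycyclobut-3-ene-1,2-dione F4 and converted with (COCl)2 and cat. DMF (CH2Cl2) into 3-chloro-4-methoxycyclobut-3-ene-1,2-dione F5. This vinylogous acid chloride would be reduced with Bu3SnH under Pd(PPh3)4 catalysis (toluene, rt), the known palladium-catalysed hydrostannolysis of acyl chlorides, to return at 10.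

**Further compounds**
F1 | step 7 | 6-iodo-3-methoxy-2-[3,4,5-tris(methoxymethoxy)phenyl]-4H-pyran-4-one | COCOc1cc(-c2oc(I)cc(=O)c2OC)cc(OCOC)c1OCOC
F2 | step 8 | 3-methoxy-4-{5-methoxy-4-oxo-6-[3,4,5-tris(methoxymethoxy)phenyl]-4H-pyran-2-yl}-4-(trimethylsilyloxy)cyclobut-2-en-1-one (racemic) | COC1=CC(=O)C1(O[Si](C)(C)C)c1cc(=O)c(OC)c(-c2cc(OCOC)c(OCOC)c(OCOC)c2)o1
F3 | step 8 | 5-hydroxy-3,7-dimethoxy-8-(trimethylsilyloxy)-2-[3,4,5-tris(methoxymethoxy)phenyl]-4H-chromen-4-one | COCOc1cc(-c2oc3c(O[Si](C)(C)C)c(OC)cc(O)c3c(=O)c2OC)cc(OCOC)c1OCOC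
F4 | step 6 | 3-hydroxy-4-methoxycyclobut-3-ene-1,2-dione | COC1=C(O)C(=O)C1=O
F5 | step 6 | 3-chloro-4-methoxycyclobut-3-ene-1,2-dione | COC1=C(Cl)C(=O)C1=O
A1 | direct plan | 2-methoxybenzene-1,4-diol (methoxyhydroquinone) | COc1cc(O)ccc1O
A2 | direct plan | 1-(2,5-dihydroxy-4-methoxyphenyl)-2-methoxyethan-1-one | COCC(=O)c1cc(O)c(OC)cc1O
A3 | direct plan | 3,4,5-tris(benzyloxy)benzoyl chloride | O=C(Cl)c1cc(OCc2ccccc2)c(OCc2ccccc2)c(OCc2ccccc2)c1
A4 | direct plan | 1-(2,5-dihydroxy-4-methoxyphenyl)-2-methoxy-3-[3,4,5-tris(benzyloxy)phenyl]propane-1,3-dione | COC(C(=O)c1cc(O)c(OC)cc1O)C(=O)c1cc(OCc2ccccc2)c(OCc2ccccc2)c(OCc2ccccc2)c1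
A5 | direct plan | 2-methoxy-5-{2-methoxy-3-oxo-3-[3,4,5-tris(benzyloxy)phenyl]propanoyl}cyclohexa-2,5-diene-1,4-dione | COC(C(=O)C1=CC(=O)C(OC)=CC1=O)C(=O)c1cc(OCc2ccccc2)c(OCc2ccccc2)c(OCc2ccccc2)c1
A6 | direct plan | 5,8-dihydroxy-3,7-dimethoxy-2-[3,4,5-tris(benzyloxy)phenyl]-4H-chromen-4-one | COc1cc(O)c2c(=O)c(OC)c(-c3cc(OCc4ccccc4)c(OCc4ccccc4)c(OCc4ccccc4)c3)oc2c1O
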